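## Structural features

The target 20 is an achiral C38 ester with no stereocentre and no stereogenic double bond. It is 19-(furan-2-yl)nonadeca-5,7-diynoic acid esterified with 11-(furan-2-yl)undeca-4,6-diyn-1-ol. Each half ends in a 2-monosubstituted furan, joined through a saturated chain (eleven CH2 in the acyl half, four CH2 in the alkoxy half) to an unsymmetrical conjugated 1,3-diyne (C5≡C6–C7≡C8 in the acyl half, C4'≡C5'–C6'≡C7' in the alkoxy half). Both diynes sit three methylenes away from the ester group. The fragile groups are the diynes (light, heat, radicals, strong base), the 2-alkylfurans (acid, electrophilic halogen, oxidants) and the ester (nucleophiles, organolithiums). There is no ring to build and nothing to set stereochemically. The difficulty is connectivity: two unsymmetrical sp–sp linkages that must be made without homocoupling, and an ester that joins two sensitive halves. The key step exploits the acyl carbon C1, the methylenes C2–C4 and the triple bond C5≡C6: these are the six carbons of a cyclohexane-1,3-dione, and the pattern "C1 ester carbonyl, C5≡C6 alkyne" is the product side of a Grob-type fragmentation of a 3-triflyloxycyclohex-2-enone whose ring carbon 2 already carries the C7≡C8 alkynyl group.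

## Logic of the disconnections

20 ⇒ 9 + 17. In one sentence: 20 arises when 18 (the lithium alkoxide of 9) opens the six-membered ring of 17 by carbonyl addition and Grob-type fragmentation. The bonds formed forward are the ester bond C1–O1' and the second π bond of C5≡C6; backwards, a σ bond is drawn between C1 and C6 and a triflate is placed on C5, which gives a carbocycle made of C1–C6. The cut is made here because C1 and C5 stand in the 1,5-relationship that a 1,3-dione ring encodes. The gain is that the halves are joined and the acyl-half diyne is completed in the last step, without a second copper coupling and without a free diynoic acid; 17 has one triple bond and no ester. The demand is that 18 adds to the ring carbonyl of 17 and not to the triflate-bearing carbon or to sulfur, and that adduct 19 fragments faster than it reverts.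

17 ⇒ 16 ⇒ 15. The O–S bond of the triflate is cut, then the enol O–H is traced back to an O–ethyl group. 16 is a symmetrical 2-substituted 1,3-dione, so sulfonylation can give only one regioisomer. The ethyl vinylogous ester of 15 masks the acidic dione during the metal-catalysed coupling. The forward demand is a hydrolysis mild enough for the 2-alkylfuran and for the alkyne next to the enol.

15 ⇒ 14 + 12. The cut is the C6–C7 bond, which is the central σ bond of the acyl-half diyne in 20 but an sp2–sp bond at this stage. Making it by palladium/copper coupling of a vinyl iodide with a terminal alkyne avoids a bromoalkyne that carries a furan. The demand is oxidative addition into a hindered, electron-rich C–I bond.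

14 ⇒ 13. The C–I bond is cut; the α-carbon of the push–pull enone in 13 is its nucleophilic site, so electrophilic iodination is regiospecific.

12 ⇒ 11 + 5, and 11 ⇒ 2 + 10. The cuts are the sp–sp3 bond C8–C9 and the bond between C19 and the 2-furyl carbon. This reduces the long arm to a C2 unit, a C11 α,ω-dihalide and the metalated heterocycle. The demand is mono-alkylation of 10, met by using it in excess.

9 ⇒ 6 + 8, and 8 ⇒ 7. The cut is the sp–sp bond C5'–C6'. The bromine is placed on the furan-free partner 8, because electrophilic bromine sources attack 2-alkylfurans. The demand is hetero- over homocoupling.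

6 ⇒ 4 + 5, and 4 ⇒ 2 + 3. The cuts are the sp–sp3 bond C7'–C8' and the bond between C11' and the 2-furyl carbon. The demand on 3 is displacement of bromide with the chloride kept for the next step.

2 ⇒ 1. The C–Li bond is traced back to the C2–H bond of the parent heterocycle, the most acidic position next to the ring oxygen. One batch of 2 serves both alkylations, so the two furan-bearing arms start from a single metalation.

## Other disconnections considered

Alternative 1: Cut the ester C1–O bond and the C6–C7 sp–sp bond of the acyl half. Forward, Cadiot–Chodkiewicz coupling of 12 with 6-bromohex-5-ynoic acid A1 would give 19-(furan-2-yl)nonadeca-5,7-diynoic acid A2, and carbodiimide esterification of A2 with 9 would give 20. This is the route most chemists would draw first, and it is two steps shorter. The chosen plan is preferred on two chemical grounds. A second copper-mediated heterocoupling is expected to give symmetrical diynes by halogen–copper exchange, and these are hard to separate from A2 because all are long non-polar chains; a unimolecular fragmentation cannot homocouple. The free diynoic acid A2, a polymerisable diacetylene, also never has to be isolated and activated.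

Alternative 2: Form each diyne by a 1,2-alkynyl shift (Fritsch–Buttenberg–Wiechell rearrangement). For the acyl half, the dibromoalkene 2-[18-[(tert-butyldimethylsilyl)oxy]-12-(dibromomethylidene)octadec-13-yn-1-yl]furan A3 would be treated with n-BuLi; the alkylidene carbenoid would rearrange to tert-butyl{[19-(furan-2-yl)nonadeca-5,7-diyn-1-yl]oxy}dimethylsilane A4. Each diyne then costs three operations (ynone, dibromo-olefination, rearrangement). The acyl half must be carried at the alcohol oxidation level and oxidised later in the presence of an oxidation-sensitive furan. The organolithium excludes the ester, so the rearrangement cannot serve as a late convergent step. The chosen plan makes an alkyne and the ester in one operation.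

Alternative 3: Cut the two sp–sp3 bonds that flank each diyne and take each C4 unit intact from 1,4-bis(trimethylsilyl)buta-1,3-diyne A5. Forward, mono-desilylation and lithiation of A5 and alkylation with 2-(4-iodobutyl)furan A6 would give trimethyl[8-(furan-2-yl)octa-1,3-diyn-1-yl]silane A7; desilylation and a second alkylation at the other terminus would follow, then the same sequence for the acyl half and an esterification. This needs four alkylations of weakly nucleophilic diynyl anions, the handling of terminal 1,3-diynes (the least stable members of this family) and a masked 4-halobutanoate that is prone to cyclisation. The ester junction would still be a separate step, so the plan is longer and settles less per step.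

Key step: step 12

Remark on the chemistry: 20 has no stereogenic element, so no descriptor is needed. 16 is written as the enol tautomer of the symmetrical 1,3-dione. 1, 3, 5, 7, 10 and 13 are taken as commercial. 2 is prepared once in step 1 as a THF solution, kept at 0 °C, and divided on the same day between steps 2 and 6.

## Route

Step 1
Reactants: 1 furan
Product: 2 2-furyllithium
Conditions: n-BuLi, THF, −78 to 0 °C; solution titrated, kept at 0 °C
Reagents that add atoms: n-butyllithium, [Li]CCCC
Why: α-Lithiation (deprotonation) of furan at C2, the most acidic ring position next to oxygen; the THF solution is stable at 0 °C for the hours needed and one batch is divided between the alkylations of steps 2 and 6.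

Step 2
Reactants: 2 2-furyllithium; 3 1-bromo-4-chlorobutane
Product: 4 2-(4-chlorobutyl)furan
Conditions: first portion of the solution of 2, THF, then 3, −78 °C to rt
Reagents that add atoms: none
Why: SN2 alkylation of a heteroaryllithium by a primary halide; bromide is displaced much faster than chloride, so the chloride is kept for step 3.

Step 3
Reactants: 4 2-(4-chlorobutyl)furan; 5 lithium acetylide ethylenediamine complex
Product: 6 2-(hex-5-yn-1-yl)furan
Conditions: 5, NaI (cat.), DMSO, rt
Reagents that add atoms: none
Why: SN2 alkylation of lithium acetylide by a primary chloride in DMSO, helped by in situ halide exchange (Finkelstein); the furan is inert to these basic conditions.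

Step 4
Reactants: 7 pent-4-yn-1-ol
Product: 8 5-bromopent-4-yn-1-ol
Conditions: NBS, AgNO3 (cat.), acetone, rt, dark
Reagents that add atoms: N-bromosuccinimide, BrN1C(=O)CCC1=O
Why: Silver-catalysed electrophilic bromination of a terminal alkyne through the silver acetylide; the free hydroxyl is tolerated and the bromination is done on the partner that has no furan.

Step 5
Reactants: 6 2-(hex-5-yn-1-yl)furan; 8 5-bromopent-4-yn-1-ol
Product: 9 11-(furan-2-yl)undeca-4,6-diyn-1-ol
Conditions: CuCl (cat.), NH2OH·HCl, 30% aq. n-BuNH2, Et2O, 0 °C, slow addition of 8
Reagents that add atoms: none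
Why: Cadiot–Chodkiewicz coupling of the copper acetylide of 6 with bromoalkyne 8; hydroxylamine keeps the copper monovalent and slow addition of 8 limits homocoupling.

Step 6
Reactants: 2 2-furyllithium; 10 1,11-dibromoundecane
Product: 11 2-(11-bromoundecyl)furan
Conditions: second portion of the solution of 2 added to 10 (3 equiv), THF, −78 °C to rt
Reagents that add atoms: none
Why: The same SN2 alkylation of a heteroaryllithium as in step 2; inverse addition to an excess of the dibromide favours mono-alkylation, and unreacted 10 is recovered by distillation.

Step 7
Reactants: 11 2-(11-bromoundecyl)furan; 5 lithium acetylide ethylenediamine complex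
Product: 12 2-(tridec-12-yn-1-yl)furan
Conditions: 5, DMSO, rt
Reagents that add atoms: none
Why: SN2 alkylation of lithium acetylide by a primary bromide, the standard two-carbon homologation to a terminal alkyne.

Step 8
Reactants: 13 3-ethoxycyclohex-2-en-1-one
Product: 14 3-ethoxy-2-iodocyclohex-2-en-1-one
Conditions: NIS, MeCN, rt, dark
Reagents that add atoms: N-iodosuccinimide, IN1C(=O)CCC1=O
Why: Electrophilic iodination of the push–pull alkene at its nucleophilic α-carbon, followed by loss of a proton; only C2 can react.

Step 9
Reactants: 14 3-ethoxy-2-iodocyclohex-2-en-1-one; 12 2-(tridec-12-yn-1-yl)furan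
Product: 15 3-ethoxy-2-[13-(furan-2-yl)tridec-1-yn-1-yl]cyclohex-2-en-1-one
Conditions: PdCl2(PPh3)2 (cat.), CuI (cat.), i-Pr2NH, THF, degassed, rt
Reagents that add atoms: none
Why: Sonogashira coupling of an α-iodoenone with a terminal alkyne (oxidative addition of zerovalent palladium into C–I, transmetalation from the copper acetylide, reductive elimination); the vinylogous ester and the furan are inert.

Step 10
Reactants: 15 3-ethoxy-2-[13-(furan-2-yl)tridec-1-yn-1-yl]cyclohex-2-en-1-one
Product: 16 2-[13-(furan-2-yl)tridec-1-yn-1-yl]-3-hydroxycyclohex-2-en-1-one
Conditions: 1 M aq. HCl, THF, rt; buffered work-up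
Reagents that add atoms: water, O
Why: Acid-catalysed hydrolysis of a vinylogous ester (addition of water at C3, loss of ethanol) to the enolised 1,3-dione; dilute acid at rt without any metal should leave the 2-alkylfuran and the alkyne untouched.

Step 11
Reactants: 16 2-[13-(furan-2-yl)tridec-1-yn-1-yl]-3-hydroxycyclohex-2-en-1-one
Product: 17 2-[13-(furan-2-yl)tridec-1-yn-1-yl]-3-oxocyclohex-1-en-1-yl trifluoromethanesulfonate
Conditions: Tf2O, pyridine, CH2Cl2, −78 °C; used at once
Reagents that add atoms: trifluoromethanesulfonic anhydride, O=S(=O)(OS(=O)(=O)C(F)(F)F)C(F)(F)F
Why: O-Sulfonylation of the enol of a symmetrical 1,3-dione, the standard preparation of vinylogous acyl triflates; the symmetry of 16 allows a single regioisomer.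

Step 12
Reactants: 9 11-(furan-2-yl)undeca-4,6-diyn-1-ol; 17 2-[13-(furan-2-yl)tridec-1-yn-1-yl]-3-oxocyclohex-1-en-1-yl trifluoromethanesulfonate
Product: 20 11-(furan-2-yl)undeca-4,6-diyn-1-yl 19-(furan-2-yl)nonadeca-5,7-diynoate, via lithium alkoxide 18 (not isolated), via lithium hemiketal alkoxide 19 (not isolated)
Conditions: 9, n-BuLi (1 equiv), THF, −78 °C; then 17, −78 to 0 °C; aq. NH4Cl
Reagents that add atoms: n-butyllithium, [Li]CCCC (supplies only the lithium of 18 and 19)
Why: Proposed new method: the closest known reaction type is the nucleophile-triggered addition/C–C fragmentation of cyclic vinylogous acyl triflates, established with organometallic, hydride, enolate and lithium amide nucleophiles and with 2-alkyl or 2-aryl substituents; the extension proposed is an alkoxide trigger together with a 2-alkynyl substituent, so that the product is an ester of a conjugated diyne. Lithium alkoxide 18 adds reversibly to the ring carbonyl (ring C1) of 17 and gives hemiketal alkoxide 19. In 19 the ring C1–C2 σ bond is held antiperiplanar to the C3–OTf bond across the ring double bond, so collapse of the alkoxide to the ester carbonyl pushes the C1–C2 electrons into a new π bond between C2 and C3 while triflate leaves (Grob-type fragmentation); this opens the six-membered ring and turns ring C1, C6–C4, C3 and C2 into C1, C2–C4, C5 and C6 of the acyl chain. No ring is closed and no stereocentre is formed; the step makes the C1–O ester bond and the C5≡C6 triple bond together and so joins the two halves. The fragmentation is irreversible, driven by loss of triflate, ester resonance and conjugation of the new triple bond with the existing one, and it should therefore drain the unfavourable hemiketal equilibrium. The selectivity needed is attack at the carbonyl carbon and not at ring C3 (addition–elimination) or at sulfur (triflyl transfer); it is supported by the hard lithium alkoxide at low temperature, by the weak donor ability of the triflate oxygen, which leaves the C1 carbonyl ketone-like, and by the fact that only the carbonyl adduct has a low-barrier unimolecular exit. Residual 18 cannot scramble the product, since transesterification returns the same ester, and the diynes, furans and propargylic positions should not react with an alkoxide at or below 0 °C.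

## Compound list

1 | furan | c1ccoc1 | starting material
2 | 2-furyllithium | [Li]c1ccco1 | intermediate
3 | 1-bromo-4-chlorobutane | ClCCCCBr | starting material
4 | 2-(4-chlorobutyl)furan | ClCCCCc1ccco1 | intermediate
5 | lithium acetylide ethylenediamine complex | [Li]C#C.NCCN | starting material
6 | 2-(hex-5-yn-1-yl)furan | C#CCCCCc1ccco1 | intermediate
7 | pent-4-yn-1-ol | C#CCCCO | starting material
8 | 5-bromopent-4-yn-1-ol | OCCCC#CBr | intermediate
9 | 11-(furan-2-yl)undeca-4,6-diyn-1-ol | OCCCC#CC#CCCCCc1ccco1 | intermediate
10 | 1,11-dibromoundecane | BrCCCCCCCCCCCBr | starting material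
11 | 2-(11-bromoundecyl)furan | BrCCCCCCCCCCCc1ccco1 | intermediate
12 | 2-(tridec-12-yn-1-yl)furan | C#CCCCCCCCCCCCc1ccco1 | intermediate
13 | 3-ethoxycyclohex-2-en-1-one | CCOC1=CC(=O)CCC1 | starting material
14 | 3-ethoxy-2-iodocyclohex-2-en-1-one | CCOC1=C(I)C(=O)CCC1 | intermediate
15 | 3-ethoxy-2-[13-(furan-2-yl)tridec-1-yn-1-yl]cyclohex-2-en-1-one | CCOC1=C(C#CCCCCCCCCCCCc2ccco2)C(=O)CCC1 | intermediate
16 | 2-[13-(furan-2-yl)tridec-1-yn-1-yl]-3-hydroxycyclohex-2-en-1-one (enol of the 1,3-dione) | OC1=C(C#CCCCCCCCCCCCc2ccco2)C(=O)CCC1 | intermediate
17 | 2-[13-(furan-2-yl)tridec-1-yn-1-yl]-3-oxocyclohex-1-en-1-yl trifluoromethanesulfonate | O=C1CCCC(OS(=O)(=O)C(F)(F)F)=C1C#CCCCCCCCCCCCc1ccco1 | intermediate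
18 | lithium 11-(furan-2-yl)undeca-4,6-diyn-1-olate | [Li+].[O-]CCCC#CC#CCCCCc1ccco1 | intermediate
19 | lithium 1-{[11-(furan-2-yl)undeca-4,6-diyn-1-yl]oxy}-2-[13-(furan-2-yl)tridec-1-yn-1-yl]-3-[(trifluoromethanesulfonyl)oxy]cyclohex-2-en-1-olate (racemic, transient) | [Li+].[O-]C1(OCCCC#CC#CCCCCc2ccco2)CCCC(OS(=O)(=O)C(F)(F)F)=C1C#CCCCCCCCCCCCc1ccco1 | intermediate
20 | 11-(furan-2-yl)undeca-4,6-diyn-1-yl 19-(furan-2-yl)nonadeca-5,7-diynoate | O=C(CCCC#CC#CCCCCCCCCCCCc1ccco1)OCCCC#CC#CCCCCc1ccco1 | target

## Step count and least certain steps

Total step count: 12. Longest linear sequence: 7 steps (steps 1, 6, 7, 9, 10, 11 and 12, from 1 to 20).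

Step 12 (key step; it bears the label "Proposed new method:"). The most likely failure is diversion of the alkoxide from the ring carbonyl to the triflate-bearing carbon (addition–elimination) or to sulfur (triflyl transfer). Both paths would consume 17 without breaking the ring. The hemiketal equilibrium may also lie too far back for fragmentation to compete. The fallback uses known chemistry and sets out from compounds 9 and 12. Carbodiimide (Steglich) esterification of 9 with commercial hex-5-ynoic acid (DCC, DMAP, CH2Cl2) would give 11-(furan-2-yl)undeca-4,6-diyn-1-yl hex-5-ynoate F1. Separately, 12 would be deprotonated at the alkyne only (n-BuLi, 1 equiv, THF, −78 °C) and the acetylide quenched with NBS to give 2-(13-bromotridec-12-yn-1-yl)furan F2, without exposing the furan to free electrophilic bromine. Cadiot–Chodkiewicz coupling of F1 with F2 (CuCl, NH2OH·HCl, aq. EtNH2, MeOH/THF, 0 °C) comes back to the route at 20.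

Step 10. The most likely failure is acid-promoted cyclisation of the enol oxygen onto the neighbouring alkyne (5-endo-dig, to a fused furan), or acid-induced opening and oligomerisation of the 2-alkylfuran during the hydrolysis. The fallback unveils the dione with fluoride and sets out from compound 12. Cyclohexane-1,3-dione and 2-(trimethylsilyl)ethanol (TsOH cat., toluene, water removal) would give 3-[2-(trimethylsilyl)ethoxy]cyclohex-2-en-1-one F3. Iodination with NIS would give 2-iodo-3-[2-(trimethylsilyl)ethoxy]cyclohex-2-en-1-one F4. Sonogashira coupling with 12 would give 2-[13-(furan-2-yl)tridec-1-yn-1-yl]-3-[2-(trimethylsilyl)ethoxy]cyclohex-2-en-1-one F5. Treatment with n-Bu4NF (THF, 0 °C) would release, by β-elimination, tetrabutylammonium 2-[13-(furan-2-yl)tridec-1-yn-1-yl]-3-oxocyclohex-1-en-1-olate F6, which would be trapped in the same flask with PhNTf2. This comes back to the route at 17, without acid and without isolating 16.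

Step 9. The most likely failure is slow oxidative addition into the hindered, electron-rich C–I bond, which would let copper-mediated oxidative homocoupling of 12 take over. The fallback removes copper acetylides and sets out from compound 12. Lithiation at the alkyne (n-BuLi, THF, −78 °C) and quenching with n-Bu3SnCl would give tributyl[13-(furan-2-yl)tridec-1-yn-1-yl]stannane F7. Stille coupling of F7 with 14 (Pd(PPh3)4, DMF, 60 °C) comes back to the route at 15.

Step 5. The most likely failure is homocoupling of either partner through halogen–copper exchange, which would give symmetrical diynes of similar polarity. The fallback builds the diyne without a bromoalkyne and sets out from compound 6. Palladium/copper coupling of 6 with an excess of (Z)-1,2-dichloroethene (Pd(PPh3)4, CuI, n-BuNH2, Et2O) would give 2-[(7Z)-8-chlorooct-7-en-5-yn-1-yl]furan F8. Elimination and metalation with LiN(i-Pr)2 (2.2 equiv, THF, −78 °C) would give lithium 8-(furan-2-yl)octa-1,3-diyn-1-ide F9, not isolated. Opening of oxetane in the presence of BF3·OEt2 at −78 °C comes back to the route at 9.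

## Further compounds

F1 | step 12 | 11-(furan-2-yl)undeca-4,6-diyn-1-yl hex-5-ynoate | C#CCCCC(=O)OCCCC#CC#CCCCCc1ccco1
F2 | step 12 | 2-(13-bromotridec-12-yn-1-yl)furan | BrC#CCCCCCCCCCCCc1ccco1
F3 | step 10 | 3-[2-(trimethylsilyl)ethoxy]cyclohex-2-en-1-one | C[Si](C)(C)CCOC1=CC(=O)CCC1
F4 | step 10 | 2-iodo-3-[2-(trimethylsilyl)ethoxy]cyclohex-2-en-1-one | C[Si](C)(C)CCOC1=C(I)C(=O)CCC1
F5 | step 10 | 2-[13-(furan-2-yl)tridec-1-yn-1-yl]-3-[2-(trimethylsilyl)ethoxy]cyclohex-2-en-1-one | C[Si](C)(C)CCOC1=C(C#CCCCCCCCCCCCc2ccco2)C(=O)CCC1
F6 | step 10 | tetrabutylammonium 2-[13-(furan-2-yl)tridec-1-yn-1-yl]-3-oxocyclohex-1-en-1-olate | CCCC[N+](CCCC)(CCCC)CCCC.[O-]C1=C(C#CCCCCCCCCCCCc2ccco2)C(=O)CCC1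
F7 | step 9 | tributyl[13-(furan-2-yl)tridec-1-yn-1-yl]stannane | CCCC[Sn](CCCC)(CCCC)C#CCCCCCCCCCCCc1ccco1
F8 | step 5 | 2-[(7Z)-8-chlorooct-7-en-5-yn-1-yl]furan | Cl/C=C\C#CCCCCc1ccco1
F9 | step 5 | lithium 8-(furan-2-yl)octa-1,3-diyn-1-ide | [Li]C#CC#CCCCCc1ccco1
A1 | alternative 1 | 6-bromohex-5-ynoic acid | OC(=O)CCCC#CBr
A2 | alternative 1 | 19-(furan-2-yl)nonadeca-5,7-diynoic acid | OC(=O)CCCC#CC#CCCCCCCCCCCCc1ccco1
A3 | alternative 2 | 2-[18-[(tert-butyldimethylsilyl)oxy]-12-(dibromomethylidene)octadec-13-yn-1-yl]furan | BrC(Br)=C(CCCCCCCCCCCc1ccco1)C#CCCCCO[Si](C)(C)C(C)(C)C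
A4 | alternative 2 | tert-butyl{[19-(furan-2-yl)nonadeca-5,7-diyn-1-yl]oxy}dimethylsilane | CC(C)(C)[Si](C)(C)OCCCCC#CC#CCCCCCCCCCCCc1ccco1
A5 | alternative 3 | 1,4-bis(trimethylsilyl)buta-1,3-diyne | C[Si](C)(C)C#CC#C[Si](C)(C)C
A6 | alternative 3 | 2-(4-iodobutyl)furan | ICCCCc1ccco1
A7 | alternative 3 | trimethyl[8-(furan-2-yl)octa-1,3-diyn-1-yl]silane | C[Si](C)(C)C#CC#CCCCCc1ccco1
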